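A pitfall with scattered readings is to take two equal numbers as proof that two runs are equal, so I began by comparing the blue and teal runs with their scatter in mind.

all flasks: gas phase 47 mM (held)
- blue: substrate 0.15 M; run made earlier
- teal: substrate 0.60 M; run made earlier
- flask: substrate 0.30 M; time 20 min

| blue: time / min | blue: target / % | teal: time / min | teal: target / % |
|---|---|---|---|
| 1.50 | 0 | 1.50 | 0 |
| 2.50 | 3 | 2.50 | 2 |
| 4.00 | 3 | 4.00 | 1 |
| 6.00 | 4 | 6.00 | 5 |
| 8.00 | 5 | 8.00 | 4 |
| 12.0 | 10 | 12.0 | 5 |
| 20.0 | 13 | 20.0 | 13 |

(scatter of a reading: 1.5 percentage points)

- the numbers in the tables scatter by 1.5 percentage points (one standard deviation)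
- at the start none of the gas phase is in solution

* the target standing at 20 min, as a percentage of the substrate charged
* the change that raises the amount of target at 20 min, in percent of the substrate charged most ("none" if none brings more than 2 percentage points) (birch / oak / none)
* amount of target at 20 min, in percent of the substrate charged, after birch

- birch: doubling the transfer coefficient of the gas phase, all else as stated
- oak: doubling the saturation concentration of gas phase, all else as stated

The teal charge was 4.00 times the blue one, yet the two runs read 13% and 13% at 20.0 min, equal within the scatter. With the gas phase held, I took the substrate as pseudo-first-order, an assumption that these two readings allow but do not prove. Counting reacted substrate as target, the fraction left, f, and the half-life, τ, were: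

f = 87.0%

τ = ln(2) × t / ln(1/f) = 99.5 min

This τ, the substrate half-life, is the time in which the substrate falls to half at the pace the runs show.

I then ran the flask, charged with 0.30 M, in slow motion. At the start none of the gas phase was in solution, and both runs read 0% at 1.50 min, so I expected the flask to open with gas dissolving. Through the middle the readings climbed, reaching 5% and 4% at 8.00 min. At the end, the flask had counted n half-lives:

n = t/τ = 0.201

substrate left = 87.0%, so target = 13.0%

Both runs held the gas at 47 mM, so τ gave me no reckoning for birch or oak.

The forecast gave 12.5% (range 11% to 14%), chose oak, and put birch at 13%, holding that “Doubling the transfer coefficient only halves the lag”.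

The flask gave 13.1% of target with 84.6% of substrate left. Oak added 8.2 percentage points and birch 4.9 points, so oak was best, and birch reached 18.0%, more than the forecast's figure.

    target → over-reaction product (k = 0.00820 min⁻¹)
    substrate + dissolved gas → target (k = 0.580 L mol⁻¹ min⁻¹)
    dissolved gas ⇌ dormant form (K = 3.20, k = 0.140 min⁻¹)
    dissolved gas + target → over-reacted product (k = 0.610 L mol⁻¹ min⁻¹)
    gas phase ⇌ dissolved gas, rate k5*(csat - [dissolved gas]) (kL = 0.160 min⁻¹)
    2 dissolved gas → self-condensation product (k = 1.10 L mol⁻¹ min⁻¹)

On the neighbouring flask, the same charge read at 80 min, I counted 0.804 half-lives, which leaves 57.3% of the substrate. That flask held 43.0%, less than the count gave, and its dissolved gas stood at 0.0216 M, against 0.0170 M in the first flask at 20.0 min. In the neighbouring flask, target stood at 26.8%, over-reacted product at 17.9% and over-reaction product at 12.4%.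

(All runs are simulated with constants of no real substance, and the scatter is random.)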